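**Retrosynthetic overview**

- The target is a ten-membered carbocycle (C1–C10) bridged by the oxolane C1–O–C4 and fused at C6–C7 to a γ-ylidene butenolide (O, C6, C7, C11, C12). The butenolide is unveiled last from a 2-silylfuran by singlet oxygen and loss of water across C5–C6; the ring allows only the C5=C6 geometry of the target.
- The strategy rests on the homoallylic alcohol unit C8(OH)–C9H2–C10(=C14H2) inside that ring. C8–C9 is disconnected to a furan-3-carbaldehyde (C8) and a 2-substituted allyl bromide (C9, C10, C14) and is made by CrCl2 allylation, which closes the ten-membered ring onto the preformed furan and oxolane methyl ketal.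
- The cyclisation precursor is built from furan-3,4-dimethanol (arms C8 and C13 told apart by alkoxide-directed C-silylation at C12). C5–C6 comes from furyl-metal opening of the tosylate of (R)-2-methylglycidol (C4, C15), C2–C3 from acetate dianion opening of the derived epoxide (γ-lactone), and C1–C10 from a 2-lithioallyl ether adding to the lactone, followed by methyl ketal formation.
- Rings form in the order furan (bought), oxolane (lactone, then ketal), ten-membered ring (key step), butenolide (from the furan).
- Stereocentres: C4 from the glycidol; C1 held by the bridge; C8 in the key step; C10 by hydrogenation after O8 acylation (O8 and C14 are cis on the ring, so hydrogen delivered from a free 8-OH would give the 10-epimer); the side-chain centre from the same glycidol.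

Key step: step 14

Remark: positions are numbered as in the germacrane skeleton of the target (C1 hemiketal carbon, C4 oxygen-bearing methyl carbinol carbon, C5=C6 enol ether alkene, C7=C11 butenolide alkene, C8 acyloxy carbon, C10 methyl-bearing carbon, C12 lactone carbonyl, C13 acetoxymethyl carbon, C14 and C15 the methyls on C10 and C4).

**Route**

Step 1
Reactants: 1 (R)-2-methylglycidol
Product: 2 [(2S)-2-methyloxiran-2-yl]methyl 4-methylbenzenesulfonate
Conditions: TsCl, Et3N, DMAP (cat.), CH2Cl2, 0 °C
Reagents that add atoms: p-toluenesulfonyl chloride, Cc1ccc(cc1)S(Cl)(=O)=O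
Why: Sulfonylation of the primary alcohol (tosylate formation) leaves the quaternary epoxide carbon untouched, so the spatial arrangement of 1 is carried into 2 unchanged (the descriptor changes only through priorities).

Step 2
Reactants: 3 diethyl furan-3,4-dicarboxylate
Product: 4 furan-3,4-diyldimethanol
Conditions: LiAlH4, THF, 0 °C → rt; aqueous NaOH work-up
Reagents that add atoms: none
Why: Hydride reduction of both ester groups to primary alcohols is standard for furan-3,4-dicarboxylates and leaves the furan ring intact.

Step 3
Reactants: 4 furan-3,4-diyldimethanol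
Product: 5 [4-(tert-butyldimethylsilyloxymethyl)furan-3-yl]methanol
Conditions: NaH (1.0 equiv), THF, rt; t-BuMe2SiCl (1.0 equiv)
Reagents that add atoms: tert-butyldimethylsilyl chloride, CC(C)(C)[Si](C)(C)Cl
Why: Monosilylation of a symmetrical diol through its sparingly soluble monosodium alkoxide (Williamson-type O-silylation) should stop after one hydroxyl and so differentiates the future C8 (silylated) and C13 (free) arms.

Step 4
Reactants: 5 [4-(tert-butyldimethylsilyloxymethyl)furan-3-yl]methanol
Product: 8 [4-(tert-butyldimethylsilyloxymethyl)-2-(trimethylsilyl)furan-3-yl]methanol, via C2-lithio lithium alkoxide 6 (not isolated), via O-silyl C-silyl furan 7 (not isolated)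
Conditions: n-BuLi (2.2 equiv), DME, 0 °C; Me3SiCl (2.4 equiv), −78 °C → rt; then K2CO3, MeOH, rt
Reagents that add atoms: chlorotrimethylsilane, C[Si](C)(C)Cl
Why: Alkoxide-directed lithiation (complex-induced proximity effect) places lithium on the furan α-carbon next to the CH2OLi arm and not next to the weakly coordinating silyloxymethyl arm, and C- and O-silylation followed by methanolysis of the labile O–SiMe3 group leaves the C-silyl alcohol with silicon on the future C12 and the free hydroxyl on C13.

Step 5
Reactants: 8 [4-(tert-butyldimethylsilyloxymethyl)-2-(trimethylsilyl)furan-3-yl]methanol; 2 [(2S)-2-methyloxiran-2-yl]methyl 4-methylbenzenesulfonate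
Product: 12 [4-(tert-butyldimethylsilyloxymethyl)-5-{[(2S)-2-methyloxiran-2-yl]methyl}-2-(trimethylsilyl)furan-3-yl]methanol, via C5-lithio lithium alkoxide 9 (not isolated), via bis(bromomagnesium) species 10 (not isolated), via hydroxy tosylate 11 (not isolated)
Conditions: s-BuLi (2.1 equiv), TMEDA, THF, −78 °C; MgBr2·OEt2 (2.2 equiv), −78 → −40 °C; CuI (10 mol %), 2, −40 → 0 °C; then K2CO3, MeOH, rt
Reagents that add atoms: none
Why: The only remaining furan C–H (future C6) is lithiated, transmetalated to magnesium (which also stops O→C silyl migration) and, under CuI catalysis, opens the glycidyl tosylate at its unsubstituted ring carbon by SN2 with no bond to C4 broken, after which the tertiary alkoxide closes onto the CH2OTs carbon (3-exo-tet Williamson-type closure) to give the transposed epoxide with C4 already in the configuration of the target.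

Step 6
Reactants: 12 [4-(tert-butyldimethylsilyloxymethyl)-5-{[(2S)-2-methyloxiran-2-yl]methyl}-2-(trimethylsilyl)furan-3-yl]methanol
Product: 14 (5R)-5-{[3-(tert-butyldimethylsilyloxymethyl)-4-(hydroxymethyl)-5-(trimethylsilyl)furan-2-yl]methyl}-5-methyloxolan-2-one, via hydroxy acid 13 (not isolated)
Conditions: AcOH (4 equiv), LiN(iPr)2 (8 equiv), THF, 0 → 45 °C; 12, 45 °C; then 1 M HCl to pH 3, 0 °C → rt
Reagents that add atoms: acetic acid (as its dilithio enolate), CC(O)=O
Why: The carboxylic acid dianion opens the 2,2-disubstituted epoxide at its CH2 terminus by SN2 to form C2–C3, and on acidification the γ-hydroxy acid with its tertiary hydroxyl should lactonise spontaneously (5-exo-trig acyl substitution), so C1–C4 of the oxolane are in place with C4 untouched.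

Step 7
Reactants: 15 2-bromoprop-2-en-1-ol
Product: 16 (2-bromoprop-2-en-1-yloxy)triethylsilane
Conditions: Et3SiCl, imidazole, CH2Cl2, 0 °C
Reagents that add atoms: chlorotriethylsilane, CC[Si](Cl)(CC)CC
Why: Standard O-silylation of a primary allylic alcohol with a silyl chloride and imidazole.

Step 8
Reactants: 14 (5R)-5-{[3-(tert-butyldimethylsilyloxymethyl)-4-(hydroxymethyl)-5-(trimethylsilyl)furan-2-yl]methyl}-5-methyloxolan-2-one; 16 (2-bromoprop-2-en-1-yloxy)triethylsilane
Product: 18 (5R)-5-{[3-(tert-butyldimethylsilyloxymethyl)-4-(hydroxymethyl)-5-(trimethylsilyl)furan-2-yl]methyl}-5-methyl-2-[3-(triethylsilyloxy)prop-1-en-2-yl]oxolan-2-ol (lactol), via 2-lithioallyl silyl ether 17 (not isolated)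
Conditions: 16 (2.4 equiv), t-BuLi (4.8 equiv), Et2O, −78 °C; 14, THF, −78 °C; aq. NH4Cl
Reagents that add atoms: none
Why: Bromine–lithium exchange gives the 2-lithioallyl ether, one equivalent of which is spent on the free hydroxyl while a second adds once to the lactone carbonyl because the tetrahedral lithium alkoxide does not collapse at −78 °C (organolithium addition to a lactone giving a lactol), which forms C1–C10; C1 is a hemiketal of no fixed configuration at this stage.

Step 9
Reactants: 18 lactol
Product: 19 {4-(tert-butyldimethylsilyloxymethyl)-5-{[(2R)-5-hydroxy-2-methyl-5-[3-(triethylsilyloxy)prop-1-en-2-yl]oxolan-2-yl]methyl}-2-(trimethylsilyl)furan-3-yl}methyl acetate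
Conditions: Ac2O, pyridine, CH2Cl2, 0 °C → rt
Reagents that add atoms: acetic anhydride, CC(=O)OC(C)=O
Why: Acetic anhydride in pyridine acylates only the primary furylmethanol (C13), since the tertiary hemiketal hydroxyl is too hindered to react without a stronger acyl-transfer catalyst.

Step 10
Reactants: 19 lactol acetate
Product: 20 {4-(tert-butyldimethylsilyloxymethyl)-5-{[(2R,5S)-5-(3-hydroxyprop-1-en-2-yl)-5-methoxy-2-methyloxolan-2-yl]methyl}-2-(trimethylsilyl)furan-3-yl}methyl acetate
Conditions: PPTS (0.2 equiv), MeOH, 0 °C → rt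
Reagents that add atoms: methanol, CO
Why: Acid-catalysed ketalisation through the cyclic oxocarbenium ion converts the lactol into the methyl ketal while the same pyridinium acid in methanol removes the primary triethylsilyl ether (the tert-butyldimethylsilyl ether, the acetate and the C–Si bond should survive); C1 forms under equilibrating conditions as both epimers, of which the one with C10 cis to C5 across the oxolane (1S, the only one that can later bridge) is separated and the other is returned to the same conditions.

Step 11
Reactants: 20 methyl ketal allylic alcohol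
Product: 22 {5-{[(2R,5S)-5-(3-bromoprop-1-en-2-yl)-5-methoxy-2-methyloxolan-2-yl]methyl}-4-(tert-butyldimethylsilyloxymethyl)-2-(trimethylsilyl)furan-3-yl}methyl acetate, via allylic mesylate 21 (not isolated)
Conditions: MsCl, Et3N, CH2Cl2, −20 °C; then LiBr, THF, 0 °C → rt
Reagents that add atoms: lithium bromide, [Li+].[Br-]
Why: Mesylation of the primary allylic alcohol followed by SN2 displacement with bromide (Finkelstein-type substitution) gives the allylic bromide, the SN2′ pathway being degenerate for this 2-substituted allyl unit.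

Step 12
Reactants: 22 allylic bromide silyl ether
Product: 23 {5-{[(2R,5S)-5-(3-bromoprop-1-en-2-yl)-5-methoxy-2-methyloxolan-2-yl]methyl}-4-(hydroxymethyl)-2-(trimethylsilyl)furan-3-yl}methyl acetate
Conditions: Et3N·3HF, MeCN, rt → 40 °C
Reagents that add atoms: none
Why: Fluoride cleavage of the primary silyl ether with a weakly acidic HF source that contains no free amine should leave the allylic bromide, the ketal, the acetate and the furan C–Si bond alone.

Step 13
Reactants: 23 furylmethanol
Product: 24 {5-{[(2R,5S)-5-(3-bromoprop-1-en-2-yl)-5-methoxy-2-methyloxolan-2-yl]methyl}-4-formyl-2-(trimethylsilyl)furan-3-yl}methyl acetate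
Conditions: MnO2, CH2Cl2, rt
Reagents that add atoms: none
Why: MnO2 oxidises the furylic (benzylic-type) primary alcohol to the non-enolisable aldehyde under neutral conditions that do not touch the allylic bromide.

Step 14
Reactants: 24 furan aldehyde allylic bromide
Product: 26 (1S,4R,8S)-13-acetoxy-1,4-epoxy-1-methoxy-12-(trimethylsilyl)furanogermacr-10(14)-en-8-ol (furan fused at C6–C7 to the ten-membered ring), via allylchromium dichloride 25 (not isolated)
Conditions: CrCl2 (10 equiv), 4 Å molecular sieves, THF, rt, slow addition of 24 to a final 2 mM; aqueous work-up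
Reagents that add atoms: none
Why: Two equivalents of CrCl2 reduce the allylic C9–Br bond by successive one-electron transfers to the allylchromium dichloride 25 (trivalent chromium), whose two CH2 termini are equivalent by allyl transposition, and this adds to the furan aldehyde through a closed six-membered transition state in which chromium bridges C14 and the carbonyl oxygen, forming C8–C9 and leaving the C10=C14 exo-methylene; this is the Nozaki–Hiyama allylation in its known macrocyclising form. The ten-membered carbocycle C1–C10 closes in a 10-exo-trig sense onto the exocyclic C8=O, and because the furan and the cis-linked oxolane already hold eight of the ten ring atoms only the C9 and C8 ends have to meet, with slow addition at high dilution keeping intermolecular coupling down. C8 is the only new stereocentre: C9 can reach the carbonyl only from the furan face that carries the oxolane, and in the closed transition state the chromium-bound oxygen must lie toward C14, on the side of the bridging ring oxygen, which corresponds to the 8S carbinol with O8 cis to that oxygen. The step needs chemoselectivity for the aldehyde over the acetate and the ketal, which the low basicity and carbonyl selectivity of allylchromium reagents provide, and it cannot be spoiled by enolisation (the aldehyde has no α-hydrogen) or by β-elimination (no leaving group β to chromium). Should substrate control of the C8 face prove weak, a chiral sulfonamide ligand on chromium is the first adjustment.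

Step 15
Reactants: 1 (R)-2-methylglycidol
Product: 27 (S)-2-methyloxirane-2-carboxylic acid
Conditions: RuCl3·xH2O (2 mol %), NaIO4 (3 equiv), MeCN–CCl4–H2O, rt
Reagents that add atoms: sodium periodate, [Na+].[O-]I(=O)(=O)=O; water, O
Why: RuO4 generated from catalytic RuCl3 and periodate oxidises an epoxy alcohol to the epoxy acid without opening the epoxide, and the quaternary stereocentre is not involved.

Step 16
Reactants: 27 (S)-2-methyloxirane-2-carboxylic acid
Product: 28 (R)-3-chloro-2-hydroxy-2-methylpropanoic acid
Conditions: HCl (4 M in dioxane), 0 °C → rt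
Reagents that add atoms: hydrogen chloride, Cl
Why: Acid-promoted opening of the glycidic acid by chloride occurs by SN2 at the CH2 terminus, because the quaternary α-carbon next to the carboxyl group neither ionises nor suffers substitution, so the stereocentre keeps its spatial arrangement and becomes the (R)-chlorohydrin centre of the side chain.

Step 17
Reactants: 28 (R)-3-chloro-2-hydroxy-2-methylpropanoic acid
Product: 30 (R)-3-chloro-2-methyl-2-(triethylsilyloxy)propanoic acid, via silyl ester 29 (not isolated)
Conditions: Et3SiOTf (2.3 equiv), 2,6-lutidine, CH2Cl2, −78 → 0 °C; then aq. citric acid, THF, rt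
Reagents that add atoms: triethylsilyl trifluoromethanesulfonate, CC[Si](CC)(CC)OS(=O)(=O)C(F)(F)F
Why: The silyl triflate with 2,6-lutidine silylates both the tertiary hydroxyl and the carboxyl group, and mild aqueous acid hydrolyses only the silyl ester, leaving the tertiary silyl ether that masks the chlorohydrin against epoxide formation in the later basic steps.

Step 18
Reactants: 26 macrocyclic 8-carbinol; 30 (R)-3-chloro-2-methyl-2-(triethylsilyloxy)propanoic acid
Product: 32 8-O-[(2R)-3-chloro-2-methyl-2-(triethylsilyloxy)propanoyl] ester of 26, via acid chloride 31 (not isolated)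
Conditions: 30 (1.5 equiv), 1-chloro-N,N,2-trimethylprop-1-en-1-amine, CH2Cl2, 0 °C → rt; then 26, DMAP, pyridine, CH2Cl2, rt
Reagents that add atoms: none
Why: The α-chloroenamine converts the hindered acid into its acid chloride under neutral conditions and DMAP-catalysed acylation (nucleophilic acyl substitution) esterifies O8 with retention at C8; this is done before the hydrogenation because O8 and C14 are cis in the target, so a free 8-hydroxyl would steer hydrogen to the wrong face of C10.

Step 19
Reactants: 32 exo-methylene ester
Product: 33 (1S,4R,8S,10R)-10-methyl compound (C10=C14 reduced; otherwise as 32)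
Conditions: H2 (4 bar), RhCl(PPh3)3 (10 mol %), toluene, rt
Reagents that add atoms: none
Why: Homogeneous hydrogenation with the neutral catalyst RhCl(PPh3)3 reduces only the 1,1-disubstituted alkene (furan, C–Cl and silyl groups are inert) and is not directed by esters, so hydrogen should add to C10 from the face opposite the bulky O8 acyloxy group and the bridging oxygen, leaving C14 cis to O8 (10R).

Step 20
Reactants: 33 silylfuran
Product: 35 6-hydroxy-6,12-olide (γ-hydroxybutenolide; C12 carbonyl; C6 hydroxylated; C6 epimers), via furan endoperoxide 34 (not isolated)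
Conditions: O2, visible light, tetraphenylporphyrin (cat.), CH2Cl2, −78 °C; then H2O, rt
Reagents that add atoms: dioxygen, O=O
Why: Singlet oxygen adds to the furan in a [4+2] cycloaddition and the silyl group then migrates from C12 to the peroxide oxygen (regiocontrolled photooxygenation of a 2-silylfuran), which makes C12 the lactone carbonyl and C6 the hydroxylated carbon; the new C6 centre forms without control and is removed in the next step.

Step 21
Reactants: 35 γ-hydroxybutenolide
Product: 37 (1S,4R,8S,10R)-1-O-methyl 2′-O-triethylsilyl derivative of the target (5,7(11)-dien-6,12-olide), via hemiketal mesylate 36 (not isolated)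
Conditions: MsCl, Et3N, DMAP (cat.), CH2Cl2, −20 → 0 °C
Reagents that add atoms: none
Why: Sulfonylation of the pseudo-acid hydroxyl and base-induced loss of methanesulfonate through the acyloxy-stabilised cation (E1-type elimination) form C5=C6, and only the isomer with C4 and C7 cis can exist inside the ten-membered ring, which is the geometry of the target.

Step 22
Reactants: 37 protected dienolide
Product: 38 target CNP0414417.3
Conditions: 48% aq. HF, MeCN–H2O, 0 °C → rt
Reagents that add atoms: water, O
Why: Aqueous HF cleaves the tertiary triethylsilyl ether and hydrolyses the methyl ketal through the oxocarbenium ion (acetal hydrolysis), and the hemiketal hydroxyl can only return on the face opposite the C1–O–C4 bridge, so C1 has the configuration of the target.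

**Compound list**

1 | (R)-2-methylglycidol | OC[C@]1(C)CO1 | starting material
2 | [(2S)-2-methyloxiran-2-yl]methyl 4-methylbenzenesulfonate | Cc1ccc(cc1)S(=O)(=O)OC[C@]1(C)CO1 | intermediate
3 | diethyl furan-3,4-dicarboxylate | CCOC(=O)c1cocc1C(=O)OCC | starting material
4 | furan-3,4-diyldimethanol | OCc1cocc1CO | intermediate
5 | [4-(tert-butyldimethylsilyloxymethyl)furan-3-yl]methanol | OCc1cocc1CO[Si](C)(C)C(C)(C)C | intermediate
6 | C2-lithio lithium alkoxide of 5 | [Li]OCc1c([Li])occ1CO[Si](C)(C)C(C)(C)C | intermediate
7 | O-trimethylsilyl C2-trimethylsilyl derivative of 5 | C[Si](C)(C)OCc1c([Si](C)(C)C)occ1CO[Si](C)(C)C(C)(C)C | intermediate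
8 | [4-(tert-butyldimethylsilyloxymethyl)-2-(trimethylsilyl)furan-3-yl]methanol | C[Si](C)(C)c1occ(CO[Si](C)(C)C(C)(C)C)c1CO | intermediate
9 | C5-lithio lithium alkoxide of 8 | C[Si](C)(C)c1oc([Li])c(CO[Si](C)(C)C(C)(C)C)c1CO[Li] | intermediate
10 | bis(bromomagnesium) species from 9 | C[Si](C)(C)c1oc([Mg]Br)c(CO[Si](C)(C)C(C)(C)C)c1CO[Mg]Br | intermediate
11 | (2S)-3-[3-(tert-butyldimethylsilyloxymethyl)-4-(hydroxymethyl)-5-(trimethylsilyl)furan-2-yl]-2-hydroxy-2-methylpropyl 4-methylbenzenesulfonate | C[Si](C)(C)c1oc(C[C@@](O)(C)COS(=O)(=O)c2ccc(C)cc2)c(CO[Si](C)(C)C(C)(C)C)c1CO | intermediate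
12 | [4-(tert-butyldimethylsilyloxymethyl)-5-{[(2S)-2-methyloxiran-2-yl]methyl}-2-(trimethylsilyl)furan-3-yl]methanol | C[Si](C)(C)c1oc(C[C@@]2(C)CO2)c(CO[Si](C)(C)C(C)(C)C)c1CO | intermediate
13 | (4R)-5-[3-(tert-butyldimethylsilyloxymethyl)-4-(hydroxymethyl)-5-(trimethylsilyl)furan-2-yl]-4-hydroxy-4-methylpentanoic acid | C[Si](C)(C)c1oc(C[C@@](O)(C)CCC(O)=O)c(CO[Si](C)(C)C(C)(C)C)c1CO | intermediate
14 | (5R)-5-{[3-(tert-butyldimethylsilyloxymethyl)-4-(hydroxymethyl)-5-(trimethylsilyl)furan-2-yl]methyl}-5-methyloxolan-2-one | C[Si](C)(C)c1oc(C[C@@]2(C)CCC(=O)O2)c(CO[Si](C)(C)C(C)(C)C)c1CO | intermediate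
15 | 2-bromoprop-2-en-1-ol | OCC(Br)=C | starting material
16 | (2-bromoprop-2-en-1-yloxy)triethylsilane | CC[Si](CC)(CC)OCC(Br)=C | intermediate
17 | [3-(triethylsilyloxy)prop-1-en-2-yl]lithium | CC[Si](CC)(CC)OCC([Li])=C | intermediate
18 | lactol: (5R)-5-{[3-(tert-butyldimethylsilyloxymethyl)-4-(hydroxymethyl)-5-(trimethylsilyl)furan-2-yl]methyl}-5-methyl-2-[3-(triethylsilyloxy)prop-1-en-2-yl]oxolan-2-ol | C[Si](C)(C)c1oc(C[C@@]2(C)CCC(O)(O2)C(=C)CO[Si](CC)(CC)CC)c(CO[Si](C)(C)C(C)(C)C)c1CO | intermediate
19 | C13 acetate of lactol 18 | C[Si](C)(C)c1oc(C[C@@]2(C)CCC(O)(O2)C(=C)CO[Si](CC)(CC)CC)c(CO[Si](C)(C)C(C)(C)C)c1COC(C)=O | intermediate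
20 | {4-(tert-butyldimethylsilyloxymethyl)-5-{[(2R,5S)-5-(3-hydroxyprop-1-en-2-yl)-5-methoxy-2-methyloxolan-2-yl]methyl}-2-(trimethylsilyl)furan-3-yl}methyl acetate | C[Si](C)(C)c1oc(C[C@@]2(C)CC[C@](OC)(O2)C(=C)CO)c(CO[Si](C)(C)C(C)(C)C)c1COC(C)=O | intermediate
21 | allylic mesylate of 20 | C[Si](C)(C)c1oc(C[C@@]2(C)CC[C@](OC)(O2)C(=C)COS(C)(=O)=O)c(CO[Si](C)(C)C(C)(C)C)c1COC(C)=O | intermediate
22 | allylic bromide with C8 silyl ether | C[Si](C)(C)c1oc(C[C@@]2(C)CC[C@](OC)(O2)C(=C)CBr)c(CO[Si](C)(C)C(C)(C)C)c1COC(C)=O | intermediate
23 | allylic bromide with free C8 hydroxyl | C[Si](C)(C)c1oc(C[C@@]2(C)CC[C@](OC)(O2)C(=C)CBr)c(CO)c1COC(C)=O | intermediate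
24 | {5-{[(2R,5S)-5-(3-bromoprop-1-en-2-yl)-5-methoxy-2-methyloxolan-2-yl]methyl}-4-formyl-2-(trimethylsilyl)furan-3-yl}methyl acetate | C[Si](C)(C)c1oc(C[C@@]2(C)CC[C@](OC)(O2)C(=C)CBr)c(C=O)c1COC(C)=O | intermediate
25 | allylchromium dichloride from 24 | C[Si](C)(C)c1oc(C[C@@]2(C)CC[C@](OC)(O2)C(=C)C[Cr](Cl)Cl)c(C=O)c1COC(C)=O | intermediate
26 | (1S,4R,8S)-13-acetoxy-1,4-epoxy-1-methoxy-12-(trimethylsilyl)furanogermacr-10(14)-en-8-ol | C[Si](C)(C)c1oc2C[C@@]3(C)CC[C@](OC)(O3)C(=C)C[C@H](O)c2c1COC(C)=O | intermediate
27 | (S)-2-methyloxirane-2-carboxylic acid | OC(=O)[C@]1(C)CO1 | intermediate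
28 | (R)-3-chloro-2-hydroxy-2-methylpropanoic acid | OC(=O)[C@@](C)(O)CCl | intermediate
29 | triethylsilyl (R)-3-chloro-2-methyl-2-(triethylsilyloxy)propanoate | CC[Si](CC)(CC)OC(=O)[C@@](C)(O[Si](CC)(CC)CC)CCl | intermediate
30 | (R)-3-chloro-2-methyl-2-(triethylsilyloxy)propanoic acid | OC(=O)[C@@](C)(O[Si](CC)(CC)CC)CCl | intermediate
31 | (2S)-3-chloro-2-methyl-2-(triethylsilyloxy)propanoyl chloride (same spatial arrangement as 30) | ClC(=O)[C@@](C)(O[Si](CC)(CC)CC)CCl | intermediate
32 | 8-O-[(2R)-3-chloro-2-methyl-2-(triethylsilyloxy)propanoyl] ester of 26 | C[Si](C)(C)c1oc2C[C@@]3(C)CC[C@](OC)(O3)C(=C)C[C@H](OC(=O)[C@@](C)(O[Si](CC)(CC)CC)CCl)c2c1COC(C)=O | intermediate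
33 | (1S,4R,8S,10R)-10-methyl silylfuran ester | C[Si](C)(C)c1oc2C[C@@]3(C)CC[C@](OC)(O3)[C@H](C)C[C@H](OC(=O)[C@@](C)(O[Si](CC)(CC)CC)CCl)c2c1COC(C)=O | intermediate
34 | furan 6,12-endoperoxide of 33 | CC(=O)OCC1=C2C3(OOC1(O3)[Si](C)(C)C)C[C@@]4(C)CC[C@](OC)(O4)[C@H](C)C[C@@H]2OC(=O)[C@@](C)(O[Si](CC)(CC)CC)CCl | intermediate
35 | 6-hydroxy-7(11)-en-6,12-olide (γ-hydroxybutenolide, C6 epimers) | CC(=O)OCC1=C2C(O)(C[C@@]3(C)CC[C@](OC)(O3)[C@H](C)C[C@@H]2OC(=O)[C@@](C)(O[Si](CC)(CC)CC)CCl)OC1=O | intermediate
36 | C6 methanesulfonate of 35 | CC(=O)OCC1=C2C(OS(C)(=O)=O)(C[C@@]3(C)CC[C@](OC)(O3)[C@H](C)C[C@@H]2OC(=O)[C@@](C)(O[Si](CC)(CC)CC)CCl)OC1=O | intermediate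
37 | 1-O-methyl 2′-O-triethylsilyl derivative of the target | CC(=O)OCC1=C2/C(=C\[C@@]3(C)CC[C@](OC)(O3)[C@H](C)C[C@@H]2OC(=O)[C@@](C)(O[Si](CC)(CC)CC)CCl)OC1=O | intermediate
38 | CNP0414417.3, (1S,4R,8S,10R)-13-acetoxy-1,4-epoxy-1-hydroxy-8-[(2R)-3-chloro-2-hydroxy-2-methylpropanoyloxy]germacra-5,7(11)-dien-6,12-olide | CC(=O)OCC1=C2/C(=C\[C@@]3(C)CC[C@](O)(O3)[C@H](C)C[C@@H]2OC(=O)[C@@](C)(O)CCl)OC1=O | target

**Step count**

Total: 22 steps. Longest linear sequence: 17 steps (steps 2–6, 8–14 and 18–22, from 3).

**Steps most likely to fail, with fallbacks**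

Step 14. The allylchromium may add to the wrong face of the aldehyde (poor or reversed facial selectivity at C8), and at insufficient dilution intermolecular allylation competes with ring closure. The fallback sets out from 24 and takes the stereochemical decision away from the ring closure. The cyclisation is run as before and the (8R)-carbinol F1, alone or mixed with 26, is oxidised with Dess–Martin periodinane (NaHCO3, CH2Cl2) to the furyl ketone F2. Reagent-controlled CBS reduction of F2 with the (R)-configured methyl oxazaborolidine and catecholborane (toluene, −78 °C; the furyl group acting as the large substituent, as in aryl alkyl ketones) should then give the 8S alcohol, and the route is rejoined at 26.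

Step 19. Hydrogen may be delivered to the face of C10 that is syn to O8, through residual coordination to the ester carbonyl or because the opposite face is crowded by the C2 methylene, which would give the C10 epimer. The fallback sets out from 32 and replaces kinetic face selection by thermodynamic control at the carbon α to the masked C1 carbonyl. The hydrogenation product, here the 10-epimeric methyl ketal F3, is hydrolysed (PPTS, acetone–water, rt) to the hemiketal F4. F4 is in equilibrium with its ring-opened 1-ketone, so DBU in toluene should epimerise C10 through the enol to the hemiketal F5. The configuration of F5 is that of the target, which is itself such a hemiketal and is therefore expected to carry the stable C10 configuration. PPTS in MeOH re-forms the methyl ketal, and the route is rejoined at 33.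

Step 5. The organometallic may attack the sulfonate instead of the epoxide, metalation of the alkoxide-bearing furan may be incomplete, or the neighbouring silyl group may migrate from oxygen to carbon before the coupling. The fallback sets out from 8 (and 1) and uses an electrophile with no sulfonyl group, so that the organolithium can be used directly. An Appel reaction (PPh3, CCl4, reflux) converts 1 into (S)-2-(chloromethyl)-2-methyloxirane F6. The dilithio species 9 opens F6 at the unsubstituted ring carbon at −78 °C under BF3·OEt2 activation to give the chlorohydrin F7, and K2CO3 in MeOH closes F7 to the epoxide, so the route is rejoined at 12.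

**Further compounds**

F1 | step 14 | (1S,4R,8R)-carbinol, C8 epimer of 26 | C[Si](C)(C)c1oc2C[C@@]3(C)CC[C@](OC)(O3)C(=C)C[C@@H](O)c2c1COC(C)=O
F2 | step 14 | 8-oxo compound (furyl ketone) from F1 | C[Si](C)(C)c1oc2C[C@@]3(C)CC[C@](OC)(O3)C(=C)CC(=O)c2c1COC(C)=O
F3 | step 19 | (10S)-epimer of 33 | C[Si](C)(C)c1oc2C[C@@]3(C)CC[C@](OC)(O3)[C@@H](C)C[C@H](OC(=O)[C@@](C)(O[Si](CC)(CC)CC)CCl)c2c1COC(C)=O
F4 | step 19 | 1-hemiketal of F3 | C[Si](C)(C)c1oc2C[C@@]3(C)CC[C@](O)(O3)[C@@H](C)C[C@H](OC(=O)[C@@](C)(O[Si](CC)(CC)CC)CCl)c2c1COC(C)=O
F5 | step 19 | 1-hemiketal with the C10 configuration of the target | C[Si](C)(C)c1oc2C[C@@]3(C)CC[C@](O)(O3)[C@H](C)C[C@H](OC(=O)[C@@](C)(O[Si](CC)(CC)CC)CCl)c2c1COC(C)=O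
F6 | step 5 | (S)-2-(chloromethyl)-2-methyloxirane | ClC[C@]1(C)CO1
F7 | step 5 | (2S)-1-chloro-3-[3-(tert-butyldimethylsilyloxymethyl)-4-(hydroxymethyl)-5-(trimethylsilyl)furan-2-yl]-2-methylpropan-2-ol | C[Si](C)(C)c1oc(C[C@@](O)(C)CCl)c(CO[Si](C)(C)C(C)(C)C)c1CO
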